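**Retrosynthetic overview**

- The C10′/C13′ 1,4-diketone of the side chain is carried as a 2-alkyl-5-methylfuran and unmasked last by aqueous acid; this leads back to an (S)-3-(furylnonyl)phthalide.
- Feature the strategy rests on: in the phthalide ring, C1 (lactone carbonyl on C7a) and C3 (carbinol on C3a) are an acid-level and an alcohol-level carbon on neighbouring arene carbons. The lactone is therefore a redox isomer of an ortho keto-aldehyde (C1 as CHO, C3 as ketone).
- The lactone is the only ring formed. It is closed by Rh-catalysed enantioselective intramolecular ketone hydroacylation, which makes C3–H and C1–O2 and sets C3 as S.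
- The keto-aldehyde comes from a diol by double Swern oxidation. The diol comes from a bromo alcohol (Br–Li exchange, DMF, borohydride), itself made by Grignard addition to 2-bromo-3,5-dimethoxybenzaldehyde.
- The Grignard side chain comes from 2-methylfuran by lithiation and alkylation with 1,9-dibromononane.

Key step: step 5

Remark: 2-bromo-3,5-dimethoxybenzaldehyde is taken as a purchasable catalogue compound.
Remark: the sense of induction of the Duanphos enantiomers is assigned by analogy with simple 2-alkanoylbenzaldehydes. (S,S,R,R)-Duanphos is written as the working choice for 3S; the commercial antipode would be used if a first run showed the opposite sense.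

**Route**

Step 1
Reactants: 1 2-methylfuran; 2 1,9-dibromononane
Product: 4 2-(9-bromononyl)-5-methylfuran, via 5-methyl-2-furyllithium 3 (not isolated)
Conditions: n-BuLi (1.05 equiv), THF, −20 to 0 °C; then added to 2 (3 equiv), THF, 0 °C to rt; excess 2 recovered by distillation
Reagents that add atoms: none
Why: α-Lithiation of the furan at its only free α-position followed by SN2 alkylation with a primary bromide; the threefold excess of dibromide should hold back double alkylation.

Step 2
Reactants: 4 2-(9-bromononyl)-5-methylfuran; 5 2-bromo-3,5-dimethoxybenzaldehyde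
Product: 7 rac-1-(2-bromo-3,5-dimethoxyphenyl)-10-(5-methylfuran-2-yl)decan-1-ol, via Grignard reagent 6 (not isolated)
Conditions: Mg turnings, cat. I2, THF, 40 °C; then 5, THF, −20 to 0 °C; aq. NH4Cl
Reagents that add atoms: none
Why: Grignard addition of a primary alkylmagnesium bromide to an aromatic aldehyde; the aryl bromide does not exchange with an alkyl Grignard at this temperature, and the racemic carbinol is of no consequence because it is oxidised in step 4.

Step 3
Reactants: 7 rac-1-(2-bromo-3,5-dimethoxyphenyl)-10-(5-methylfuran-2-yl)decan-1-ol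
Product: 10 rac-1-[2-(hydroxymethyl)-3,5-dimethoxyphenyl]-10-(5-methylfuran-2-yl)decan-1-ol, via lithium alkoxide aryllithium 8 (not isolated), via lactol 9 (not isolated)
Conditions: n-BuLi (2.2 equiv), THF, −78 °C; DMF (3 equiv), −78 to 0 °C; then MeOH, NaBH4, 0 °C
Reagents that add atoms: N,N-dimethylformamide, CN(C)C=O
Why: O-deprotonation and bromine–lithium exchange give a dianion whose aryl C–Li is formylated by DMF (Bouveault formylation); the aldehyde, present as its lactol, is reduced in the same flask by borohydride, and the 2,5-dialkylfuran has no acidic α-position.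

Step 4
Reactants: 10 rac-1-[2-(hydroxymethyl)-3,5-dimethoxyphenyl]-10-(5-methylfuran-2-yl)decan-1-ol
Product: 11 2,4-dimethoxy-6-[10-(5-methylfuran-2-yl)decanoyl]benzaldehyde
Conditions: (COCl)2 (3 equiv), DMSO (6 equiv), CH2Cl2, −78 °C; Et3N (10 equiv), −78 to 0 °C
Reagents that add atoms: none
Why: Double Swern oxidation; both hydroxyls are turned into alkoxysulfonium salts at −78 °C before base is added, so no free hydroxy-aldehyde is present that could close to the lactol and over-oxidise to racemic lactone.

Step 5
Reactants: 11 2,4-dimethoxy-6-[10-(5-methylfuran-2-yl)decanoyl]benzaldehyde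
Product: 12 (3S)-5,7-dimethoxy-3-[9-(5-methylfuran-2-yl)nonyl]-2-benzofuran-1(3H)-one
Conditions: [Rh(cod)Cl]2 (2.5 mol%), (S,S,R,R)-Duanphos (5 mol%), AgNO3 (5 mol%), toluene, 80–90 °C, argon
Reagents that add atoms: none
Why: The cationic Rh(I)–bisphosphine, held by the ortho ketone, inserts into the formyl C–H to give an acyl rhodium(III) hydride; the bound C3=O then inserts into Rh–H, and C–O reductive elimination from the acyl alkoxide releases the lactone and Rh(I). This is the known enantioselective intramolecular ketone hydroacylation of 2-alkanoylbenzaldehydes to 3-alkylphthalides, applied here to a substrate with two methoxy groups and a remote furan. The five-membered lactone closes by C1–O2 reductive elimination from a six-membered acyl-alkoxide rhodacycle (Rh, C1, C7a, C3a, C3, O), formally a 5-exo-trig acylation of the C3 oxygen. C3 is the only new stereocentre: the chiral bisphosphine decides which face of the chelated ketone receives the hydride, and Re-face delivery (O > aryl > alkyl) gives 3S. The step needs hydroacylation to outrun decarbonylation of the acyl hydride and intermolecular Tishchenko dimerisation; the ketone ortho to the formyl group (flanked only by H-4, as in the parent substrates) and the coordinating nitrate counter-ion should secure this. C7–OMe is a weaker donor than the ketone, the furan offers no reducible site, and every atom of 11 is kept in 12.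

Step 6
Reactants: 12 (3S)-5,7-dimethoxy-3-[9-(5-methylfuran-2-yl)nonyl]-2-benzofuran-1(3H)-one
Product: 13 CJ-13,015, (3S)-3-(10,13-dioxotetradecyl)-5,7-dimethoxy-2-benzofuran-1(3H)-one
Conditions: AcOH/H2O (3:1), cat. H2SO4, 100 °C
Reagents that add atoms: water, O
Why: Acid-catalysed hydrolytic opening of the 2,5-dialkylfuran (reverse Paal–Knorr) should give the 1,4-diketone; the five-membered lactone re-closes if it opens, and C3 should not ionise because both methoxy groups are meta to C3a and the lactone carbonyl is ortho, so the S centre is kept.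

**Compound list**

1 | 2-methylfuran | Cc1ccco1 | starting material
2 | 1,9-dibromononane | BrCCCCCCCCCBr | starting material
3 | 5-methyl-2-furyllithium | [Li]c1ccc(C)o1 | intermediate
4 | 2-(9-bromononyl)-5-methylfuran | Cc1ccc(CCCCCCCCCBr)o1 | intermediate
5 | 2-bromo-3,5-dimethoxybenzaldehyde | COc1cc(OC)c(Br)c(C=O)c1 | starting material
6 | [9-(5-methylfuran-2-yl)nonyl]magnesium bromide | Cc1ccc(CCCCCCCCC[Mg]Br)o1 | intermediate
7 | rac-1-(2-bromo-3,5-dimethoxyphenyl)-10-(5-methylfuran-2-yl)decan-1-ol | COc1cc(OC)c(Br)c(c1)C(O)CCCCCCCCCc2ccc(C)o2 | intermediate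
8 | lithium 1-(2-lithio-3,5-dimethoxyphenyl)-10-(5-methylfuran-2-yl)decan-1-olate | COc1cc(OC)c([Li])c(c1)C(O[Li])CCCCCCCCCc2ccc(C)o2 | intermediate
9 | 5,7-dimethoxy-3-[9-(5-methylfuran-2-yl)nonyl]-1,3-dihydro-2-benzofuran-1-ol (lactol, mixture of diastereomers) | COc1cc(OC)c2C(O)OC(CCCCCCCCCc3ccc(C)o3)c2c1 | intermediate
10 | rac-1-[2-(hydroxymethyl)-3,5-dimethoxyphenyl]-10-(5-methylfuran-2-yl)decan-1-ol | COc1cc(OC)c(CO)c(c1)C(O)CCCCCCCCCc2ccc(C)o2 | intermediate
11 | 2,4-dimethoxy-6-[10-(5-methylfuran-2-yl)decanoyl]benzaldehyde | COc1cc(OC)c(C=O)c(c1)C(=O)CCCCCCCCCc2ccc(C)o2 | intermediate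
12 | (3S)-5,7-dimethoxy-3-[9-(5-methylfuran-2-yl)nonyl]-2-benzofuran-1(3H)-one | COc1cc(OC)c2c(c1)[C@H](CCCCCCCCCc3ccc(C)o3)OC2=O | intermediate
13 | CJ-13,015, (3S)-3-(10,13-dioxotetradecyl)-5,7-dimethoxy-2-benzofuran-1(3H)-one | COc1cc(OC)c2c(c1)[C@H](CCCCCCCCCC(=O)CCC(C)=O)OC2=O | target

**Step count and risks**

Total step count: 6. Longest linear sequence: 6 steps (from 2-methylfuran; aldehyde 5 enters at step 2).

Steps most likely to fail:

1. Step 5. The formyl group is flanked on both sides and sits on an electron-rich ring, so C–H insertion may be slow. Decarbonylation of the acyl hydride or chelation by C7–OMe may then compete, and facial selectivity may fall short. Fallback from 7, returning at 12: Dess–Martin oxidation of 7 should give the bromo ketone 1-(2-bromo-3,5-dimethoxyphenyl)-10-(5-methylfuran-2-yl)decan-1-one F1. CBS reduction with (R)-Me-CBS and BH3·SMe2 (aryl as the large group) should give (1S)-1-(2-bromo-3,5-dimethoxyphenyl)-10-(5-methylfuran-2-yl)decan-1-ol F2. Treatment with n-BuLi (2.2 equiv) at −78 °C, CO2 and an acidic work-up should then carboxylate the aryl position and lactonise with retention at the carbinol to give 12.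

2. Step 4. One hydroxyl may be oxidised ahead of the other, with collapse to the lactol and over-oxidation to racemic lactone; the chlorosulfonium salt may also attack the furan. Fallback from 10, returning at 11: selective silylation of the primary hydroxyl (TBSCl, imidazole, DMF, 0 °C) should give 1-[2-({[tert-butyl(dimethyl)silyl]oxy}methyl)-3,5-dimethoxyphenyl]-10-(5-methylfuran-2-yl)decan-1-ol F3. Dess–Martin oxidation of the secondary alcohol should give the silyloxy ketone 1-[2-({[tert-butyl(dimethyl)silyl]oxy}methyl)-3,5-dimethoxyphenyl]-10-(5-methylfuran-2-yl)decan-1-one F4. TBAF should free 1-[2-(hydroxymethyl)-3,5-dimethoxyphenyl]-10-(5-methylfuran-2-yl)decan-1-one F5, in equilibrium with its cyclic hemiketal. Buffered Dess–Martin oxidation of the open form (the tertiary hemiketal hydroxyl cannot be oxidised) should then give 11.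

3. Step 6. Ring opening may stop at an unfavourable equilibrium, the furan may oligomerise in hot acid, or the 1,4-diketone may undergo aldol cyclisation. Fallback from 12, returning at 13: oxidative opening of the furan with mCPBA (CH2Cl2, 0 °C) should give the enedione (3S)-3-[(11Z)-10,13-dioxotetradec-11-en-1-yl]-5,7-dimethoxy-2-benzofuran-1(3H)-one F6. Reduction of its electron-poor C=C with zinc in acetic acid at room temperature should give 13 without touching the lactone or C3.

**Further compounds**

F1 | step 5 | 1-(2-bromo-3,5-dimethoxyphenyl)-10-(5-methylfuran-2-yl)decan-1-one | COc1cc(OC)c(Br)c(c1)C(=O)CCCCCCCCCc2ccc(C)o2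
F2 | step 5 | (1S)-1-(2-bromo-3,5-dimethoxyphenyl)-10-(5-methylfuran-2-yl)decan-1-ol | COc1cc(OC)c(Br)c(c1)[C@H](CCCCCCCCCc2ccc(C)o2)O
F3 | step 4 | 1-[2-({[tert-butyl(dimethyl)silyl]oxy}methyl)-3,5-dimethoxyphenyl]-10-(5-methylfuran-2-yl)decan-1-ol | COc1cc(OC)c(CO[Si](C)(C)C(C)(C)C)c(c1)C(O)CCCCCCCCCc2ccc(C)o2
F4 | step 4 | 1-[2-({[tert-butyl(dimethyl)silyl]oxy}methyl)-3,5-dimethoxyphenyl]-10-(5-methylfuran-2-yl)decan-1-one | COc1cc(OC)c(CO[Si](C)(C)C(C)(C)C)c(c1)C(=O)CCCCCCCCCc2ccc(C)o2
F5 | step 4 | 1-[2-(hydroxymethyl)-3,5-dimethoxyphenyl]-10-(5-methylfuran-2-yl)decan-1-one | COc1cc(OC)c(CO)c(c1)C(=O)CCCCCCCCCc2ccc(C)o2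
F6 | step 6 | (3S)-3-[(11Z)-10,13-dioxotetradec-11-en-1-yl]-5,7-dimethoxy-2-benzofuran-1(3H)-one | COc1cc(OC)c2c(c1)[C@H](CCCCCCCCCC(=O)/C=C\C(C)=O)OC2=O
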